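Time the delay before target stands in each flask, and hold it against the slow leak to the isomer of the product.

| flask | substrate | enzyme | time |
|---|---|---|---|
| noon | 6.0 mM | 3.0 µM | 4.0 min |
| dusk | 20 mM | 3.0 µM | 4.0 min |
| midnight | 60 mM | 3.0 µM | 4.0 min |

    complex ⇌ enzyme + target (K1 = 0.217 M, k1 = 11200 min⁻¹)
    substrate + enzyme ⇌ complex (K2 = 57.5 M⁻¹, k2 = 1.42 × 10⁵ M⁻¹ s⁻¹)
    target ⇌ isomer of the product (K3 = 9.3, k3 = 0.0511 min⁻¹)

- "hardly changes" means that all values lie within two and a half points (for a concentration: within two and a half percent of the largest)
- run time (noon): 4.0 min

- share of target in all that became target or isomer of the product for noon, dusk, midnight, in this order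
- how the row runs (falls, then rises / hardly changes / rises all the way / rises, then falls / falls all the way)

Ask first what end the enzyme steps approach. Taken together they turn substrate into target with the constant 12.5, so target holds 92.6% of the pool of substrate and target once these two stand in balance. The enzyme charge is far smaller than the substrate charge, so the bound part is left out of the pool. The pool then drains into the isomer of the product at 0.0473 min⁻¹, and the way back is dropped while little isomer stands.

Next, ask how fast the pool fills. The enzyme works with a half-saturation concentration (the Michaelis constant) of 18.7 mM and a top rate of 33.6 mM min⁻¹. Integrating that rate law gives a charge of substrate a mean wait of the half-saturation concentration plus half the charge, divided by the top rate. This is the weak link, since the substrate does not run down to nothing. Near balance the way back adds to the way forward, and the approach quickens by the inverse of the balance share, so the wait is multiplied by that share. At noon this gives 0.598 min: the fill delay, the time the leak loses before the pool stands as target. At dusk it is 0.791 min and at midnight 1.34 min, still shorter than the leak's own time of 21.1 min.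

The leak is therefore counted from the end of the delay. At noon 85.1% of the pool is left at 4.0 min; target is the balance share of that, and the isomer is the remainder of the charge. This reckoning gives shares of 84.1%, 85.0% and 87.4%, a rise of 3.3 percentage points, wider than the band for a row that hardly changes.

The forecast, 0.20 points above this reckoning at midnight, reads 84.2%, 85.1%, 87.6%, rises all the way, on the ground that “Higher substrate saturates the enzyme and delays target formation”.

The simulation gives 84.3%, 85.2%, 87.5%, rises all the way. In the noon flask the half-life of target along the forward leak is 14 min, long against the run of 4.0 min, and the reckoned noon fill delay of 0.598 min takes 14.9% of that run. At 1.20 min, still inside the reckoned midnight delay of 1.34 min, 63.5% of the catalyst in the midnight flask stands as complex, more than the 6.04% of the noon flask at that time.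

The rate constants are invented; the run is a simulation.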